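**Plan**

- Retrosynthetic cuts: lower ring C at O1–C8a and C2–C3 (aldehyde plus o-fluoroaryl α-benzyloxy ketone), then the acyl C4–C4a bond, the interflavan C4–C6 bond, and the upper C2–aryl bond.
- Forward order: upper ring C first (chromone, (2S)-flavanone, flavan-4-ol); its C4 cation is joined to a bromofluorophenol that becomes lower ring A; the glycolyl side chain replaces Br; lower ring C is closed last.
- Enabling feature: in ketone 18 the C4 carbonyl is alpha to C3 and ortho to the fluorine-bearing C8a of ring A (a benzo-fused vinylogous acyl fluoride). C3 is therefore a nucleophile, the aldol is reversible, and C8a accepts the aldehyde oxygen by addition-elimination.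
- Stereochemistry: upper C2 from a chiral Pd/pyridine-oxazoline catalyst; upper C4 by attack anti to the 2-aryl group (2,4-trans); lower C2 in the ring closure of equilibrating aldolates under a chiral ammonium ion; lower C3 and C4 by transfer hydrogenation with dynamic kinetic resolution (all-cis).
- All hydroxyls are carried as benzyl ethers and freed in one hydrogenolysis.

Key step: step 11

Remark: the absolute sense of induction in step 3 is assigned by analogy with the closest known cases and would be confirmed on the first batch, as would the sense in step 11. The CIP label of upper C4 is S in 14 and 24 but R in 15 to 23 through priority changes only; the geometry is 2,4-trans throughout.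

**Route**

Step 1
Reactants: 1 1-(2,3,4-trihydroxyphenyl)ethan-1-one (gallacetophenone)
Product: 2 1-[3,4-bis(benzyloxy)-2-hydroxyphenyl]ethan-1-one
Conditions: BnBr (2.1 equiv), K2CO3, DMF, rt
Reagents that add atoms: benzyl bromide, BrCc1ccccc1
Why: Williamson ether synthesis; the 2-hydroxyl is hydrogen-bonded to the acetyl carbonyl and least nucleophilic, so the 3- and 4-hydroxyls should be benzylated selectively.

Step 2
Reactants: 2 1-[3,4-bis(benzyloxy)-2-hydroxyphenyl]ethan-1-one
Product: 4 7,8-bis(benzyloxy)-4H-chromen-4-one, via enaminone 3 (not isolated)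
Conditions: Me2NCH(OMe)2, toluene, 100 °C; then conc. HCl, CH2Cl2, rt
Reagents that add atoms: N,N-dimethylformamide dimethyl acetal, COC(OC)N(C)C
Why: Enaminone route to chromones; condensation at the acetyl methyl group, then acid-induced conjugate addition of the free 2-hydroxyl and loss of dimethylamine should close the pyranone ring.

Step 3
Reactants: 4 7,8-bis(benzyloxy)-4H-chromen-4-one; 5 [4-(benzyloxy)phenyl]boronic acid
Product: 6 (2S)-7,8-bis(benzyloxy)-2-[4-(benzyloxy)phenyl]-2,3-dihydro-4H-chromen-4-one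
Conditions: Pd(OCOCF3)2 (5 mol %), (R)-t-BuPyOx (6 mol %), NH4PF6 (30 mol %), H2O (5 equiv), ClCH2CH2Cl, 60 °C
Reagents that add atoms: none
Why: Palladium-catalysed asymmetric conjugate addition of an arylboronic acid to a chromone; the pyridine-oxazoline ligand selects the face of aryl transfer to C2, and the (R)-ligand is expected to give the (2S)-flavanone as the mirror image of the (S)-ligand/(R)-product pairing.

Step 4
Reactants: 6 (2S)-7,8-bis(benzyloxy)-2-[4-(benzyloxy)phenyl]-2,3-dihydro-4H-chromen-4-one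
Product: 7 (2S,4S)-7,8-bis(benzyloxy)-2-[4-(benzyloxy)phenyl]-3,4-dihydro-2H-chromen-4-ol
Conditions: NaBH4, MeOH/THF, 0 °C
Reagents that add atoms: none
Why: Borohydride reduction of the flavanone; axial hydride attack should give the 2,4-cis alcohol, whose C4 configuration is of no consequence because it is ionised in step 8.

Step 5
Reactants: 8 3-fluoro-2-hydroxybenzaldehyde
Product: 9 2-(benzyloxy)-3-fluorobenzaldehyde
Conditions: BnBr, K2CO3, DMF, rt
Reagents that add atoms: benzyl bromide, BrCc1ccccc1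
Why: Williamson ether synthesis on the single phenol.

Step 6
Reactants: 9 2-(benzyloxy)-3-fluorobenzaldehyde
Product: 11 2-(benzyloxy)-3-fluorophenol, via aryl formate 10 (not isolated)
Conditions: m-CPBA, CH2Cl2, 0 °C to rt; then K2CO3, MeOH, rt
Reagents that add atoms: 3-chloroperoxybenzoic acid, O=C(OO)c1cccc(Cl)c1
Why: Baeyer–Villiger (Dakin-type) oxidation; the electron-rich 2-alkoxyaryl group migrates to oxygen and the formate is methanolysed in the same flask.

Step 7
Reactants: 11 2-(benzyloxy)-3-fluorophenol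
Product: 12 2-(benzyloxy)-4-bromo-3-fluorophenol
Conditions: NBS, MeCN, 0 °C
Reagents that add atoms: N-bromosuccinimide, O=C1CCC(=O)N1Br
Why: Electrophilic aromatic bromination para to the free hydroxyl, the strongest director; this carbon is ortho to fluorine, becomes C4a of the lower unit, and the bromine blocks the para position for step 8.

Step 8
Reactants: 7 (2S,4S)-7,8-bis(benzyloxy)-2-[4-(benzyloxy)phenyl]-3,4-dihydro-2H-chromen-4-ol; 12 2-(benzyloxy)-4-bromo-3-fluorophenol
Product: 14 2-(benzyloxy)-6-{(2S,4S)-7,8-bis(benzyloxy)-2-[4-(benzyloxy)phenyl]-3,4-dihydro-2H-chromen-4-yl}-4-bromo-3-fluorophenol, via flavan-4-yl cation 13 (not isolated)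
Conditions: 12 (4 equiv), BF3·OEt2 (0.3 equiv), CH2Cl2, −40 to 0 °C
Reagents that add atoms: none
Why: Friedel–Crafts alkylation through the 7-alkoxy-stabilised benzylic cation; the excess phenol should attack through its only free position ortho to the hydroxyl and from the face anti to the 2-aryl group, so C4 is set 2,4-trans by 1,3-induction from C2.

Step 9
Reactants: 14 2-(benzyloxy)-6-{(2S,4S)-7,8-bis(benzyloxy)-2-[4-(benzyloxy)phenyl]-3,4-dihydro-2H-chromen-4-yl}-4-bromo-3-fluorophenol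
Product: 15 (2S,4R)-7,8-bis(benzyloxy)-2-[4-(benzyloxy)phenyl]-4-[2,3-bis(benzyloxy)-5-bromo-4-fluorophenyl]-3,4-dihydro-2H-chromene
Conditions: BnBr, K2CO3, DMF, 50 °C
Reagents that add atoms: benzyl bromide, BrCc1ccccc1
Why: Williamson ether synthesis on the remaining phenol, which removes the acidic proton before the organometallic step.

Step 10
Reactants: 15 (2S,4R)-7,8-bis(benzyloxy)-2-[4-(benzyloxy)phenyl]-4-[2,3-bis(benzyloxy)-5-bromo-4-fluorophenyl]-3,4-dihydro-2H-chromene; 16 2-(benzyloxy)-N-methoxy-N-methylacetamide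
Product: 18 2-(benzyloxy)-1-{3,4-bis(benzyloxy)-5-[(2S,4R)-7,8-bis(benzyloxy)-2-(4-benzyloxyphenyl)-3,4-dihydro-2H-chromen-4-yl]-2-fluorophenyl}ethan-1-one, via arylmagnesium chloride 17 (not isolated)
Conditions: i-PrMgCl·LiCl, THF, 0 °C to rt; then 16, 0 °C to rt; aq. NH4Cl
Reagents that add atoms: none
Why: Bromine–magnesium exchange, helped by the ortho fluorine and giving an o-fluoroaryl Grignard reagent that is stable at these temperatures, followed by Weinreb ketone synthesis, which stops at the ketone through the chelated tetrahedral intermediate.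

Step 11
Reactants: 18 2-(benzyloxy)-1-{3,4-bis(benzyloxy)-5-[(2S,4R)-7,8-bis(benzyloxy)-2-(4-benzyloxyphenyl)-3,4-dihydro-2H-chromen-4-yl]-2-fluorophenyl}ethan-1-one; 19 4-(benzyloxy)benzaldehyde
Product: 21 (2R,3R)-3,7,8-tris(benzyloxy)-2-[4-(benzyloxy)phenyl]-6-[(2S,4R)-7,8-bis(benzyloxy)-2-(4-benzyloxyphenyl)-3,4-dihydro-2H-chromen-4-yl]-2,3-dihydro-4H-chromen-4-one, via aldol adduct 20 (not isolated)
Conditions: 19 (2 equiv), O-allyl-N-(9-anthracenylmethyl)cinchonidinium or -cinchoninium bromide (10 mol %, the pseudoenantiomer giving 21), CsOH·H2O (1.5 equiv), toluene/CH2Cl2, −40 to −10 °C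
Reagents that add atoms: none
Why: Proposed new method: solid CsOH and the chiral ammonium ion should generate the C3 enolate of 18 (C3–H is alpha to the C4 carbonyl and to oxygen), which adds reversibly to aldehyde 19 to give the ion-paired aldolates 20; the aldehyde-derived alkoxide then attacks C8a, the fluorine-bearing carbon ortho to the C4 carbonyl, and fluoride leaves from the Meisenheimer-type enolate. The closest known reaction types are the chiral phase-transfer-catalysed Darzens condensation of α-halo aryl ketones with aldehydes, where equilibrating aldolates are drained by an irreversible C–O ring closure under control of the chiral cation, and the SNAr closure of chromones and chroman-4-ones from o-fluoroaryl ketones. The pyranone ring closes by a 6-endo-trig conjugate addition of O1 to the C8a=C4a–C4=O unit followed by loss of fluoride (addition-elimination). C2 is fixed in this irreversible closure by the cinchona-derived cation through Curtin–Hammett selection among the rapidly interconverting aldolates, so neither aldol diastereoselectivity nor retro-aldol matters; C3 stays epimerisable, should settle as the diequatorial 2,3-trans isomer, and is corrected in step 12. The step needs O-cyclisation at C8a in preference to dehydration to the α-benzyloxychalcone and to a five-membered closure: the carbonyl/fluoride pair makes C8a the most electrophilic ring carbon, the benzyl ether on the C3 oxygen leaves only the C2 oxygen free to cyclise, and the aldehyde cannot enolise.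

Step 12
Reactants: 21 (2R,3R)-3,7,8-tris(benzyloxy)-2-[4-(benzyloxy)phenyl]-6-[(2S,4R)-7,8-bis(benzyloxy)-2-(4-benzyloxyphenyl)-3,4-dihydro-2H-chromen-4-yl]-2,3-dihydro-4H-chromen-4-one
Product: 23 (2R,3R,4R)-3,7,8-tris(benzyloxy)-2-[4-(benzyloxy)phenyl]-6-[(2S,4R)-7,8-bis(benzyloxy)-2-(4-benzyloxyphenyl)-3,4-dihydro-2H-chromen-4-yl]-3,4-dihydro-2H-chromen-4-ol, via cis-ketone 22 (not isolated)
Conditions: RuCl[(S,S)-TsDPEN](p-cymene) (3 mol %), HCO2H/Et3N (5:2), DMF, 40 °C
Reagents that add atoms: none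
Why: Asymmetric transfer hydrogenation with dynamic kinetic resolution; C3 epimerises through the enol under the amine/formic acid conditions and the (S,S) catalyst delivers hydride to the carbonyl face anti to both the 2-aryl and the 3-benzyloxy group, a doubly matched case met only by the 2,3-cis epimer 22, so the trans ketone should drain through 22 into the all-cis alcohol with C3 and C4 set by the catalyst.

Step 13
Reactants: 23 (2R,3R,4R)-3,7,8-tris(benzyloxy)-2-[4-(benzyloxy)phenyl]-6-[(2S,4R)-7,8-bis(benzyloxy)-2-(4-benzyloxyphenyl)-3,4-dihydro-2H-chromen-4-yl]-3,4-dihydro-2H-chromen-4-ol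
Product: 24 (2R,3R,4R)-6-[(2S,4S)-7,8-dihydroxy-2-(4-hydroxyphenyl)-3,4-dihydro-2H-chromen-4-yl]-2-(4-hydroxyphenyl)-3,4-dihydro-2H-chromene-3,4,7,8-tetrol
Conditions: H2 (1 atm), Pd(OH)2/C, THF/MeOH, rt, acid-free, stopped at full debenzylation
Reagents that add atoms: none
Why: Hydrogenolysis of the seven benzyl ethers; neutral conditions, low pressure and short contact time should spare the benzylic C4–OH and C2–O1 bonds, and no stereocentre is touched.

**Compound list**

1 | 1-(2,3,4-trihydroxyphenyl)ethan-1-one (gallacetophenone) | CC(=O)c1ccc(O)c(O)c1O | starting material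
2 | 1-[3,4-bis(benzyloxy)-2-hydroxyphenyl]ethan-1-one | CC(=O)c1ccc(OCc2ccccc2)c(OCc2ccccc2)c1O | intermediate
3 | (2E)-1-[3,4-bis(benzyloxy)-2-hydroxyphenyl]-3-(dimethylamino)prop-2-en-1-one (not isolated) | CN(C)/C=C/C(=O)c1ccc(OCc2ccccc2)c(OCc2ccccc2)c1O | intermediate
4 | 7,8-bis(benzyloxy)-4H-chromen-4-one | O=c1ccoc2c(OCc3ccccc3)c(OCc3ccccc3)ccc12 | intermediate
5 | [4-(benzyloxy)phenyl]boronic acid | OB(O)c1ccc(OCc2ccccc2)cc1 | starting material
6 | (2S)-7,8-bis(benzyloxy)-2-[4-(benzyloxy)phenyl]-2,3-dihydro-4H-chromen-4-one | C(c5ccccc5)Oc1ccc([C@@H]2CC(=O)c3ccc(OCc5ccccc5)c(OCc5ccccc5)c3O2)cc1 | intermediate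
7 | (2S,4S)-7,8-bis(benzyloxy)-2-[4-(benzyloxy)phenyl]-3,4-dihydro-2H-chromen-4-ol (2,4-cis) | C(c5ccccc5)Oc1ccc([C@@H]2C[C@H](O)c3ccc(OCc5ccccc5)c(OCc5ccccc5)c3O2)cc1 | intermediate
8 | 3-fluoro-2-hydroxybenzaldehyde | O=Cc1cccc(F)c1O | starting material
9 | 2-(benzyloxy)-3-fluorobenzaldehyde | O=Cc1cccc(F)c1OCc1ccccc1 | intermediate
10 | 2-(benzyloxy)-3-fluorophenyl formate (not isolated) | O=COc1cccc(F)c1OCc1ccccc1 | intermediate
11 | 2-(benzyloxy)-3-fluorophenol | Oc1cccc(F)c1OCc1ccccc1 | intermediate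
12 | 2-(benzyloxy)-4-bromo-3-fluorophenol | Oc1ccc(Br)c(F)c1OCc1ccccc1 | intermediate
13 | (2S)-7,8-bis(benzyloxy)-2-[4-(benzyloxy)phenyl]-3,4-dihydro-2H-chromen-4-ylium, the flavan-4-yl cation (not isolated) | C(c5ccccc5)Oc1ccc([C@@H]2C[CH+]c3ccc(OCc5ccccc5)c(OCc5ccccc5)c3O2)cc1 | intermediate
14 | 2-(benzyloxy)-6-{(2S,4S)-7,8-bis(benzyloxy)-2-[4-(benzyloxy)phenyl]-3,4-dihydro-2H-chromen-4-yl}-4-bromo-3-fluorophenol (2,4-trans) | C(c5ccccc5)Oc1ccc([C@@H]2C[C@@H](c3cc(Br)c(F)c(OCc5ccccc5)c3O)c3ccc(OCc5ccccc5)c(OCc5ccccc5)c3O2)cc1 | intermediate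
15 | (2S,4R)-7,8-bis(benzyloxy)-2-[4-(benzyloxy)phenyl]-4-[2,3-bis(benzyloxy)-5-bromo-4-fluorophenyl]-3,4-dihydro-2H-chromene (2,4-trans) | C(c5ccccc5)Oc1ccc([C@@H]2C[C@@H](c3cc(Br)c(F)c(OCc5ccccc5)c3OCc5ccccc5)c3ccc(OCc5ccccc5)c(OCc5ccccc5)c3O2)cc1 | intermediate
16 | 2-(benzyloxy)-N-methoxy-N-methylacetamide | CON(C)C(=O)COCc1ccccc1 | starting material
17 | {3,4-bis(benzyloxy)-5-[(2S,4R)-7,8-bis(benzyloxy)-2-(4-benzyloxyphenyl)-3,4-dihydro-2H-chromen-4-yl]-2-fluorophenyl}magnesium chloride (not isolated) | C(c5ccccc5)Oc1ccc([C@@H]2C[C@@H](c3cc([Mg]Cl)c(F)c(OCc5ccccc5)c3OCc5ccccc5)c3ccc(OCc5ccccc5)c(OCc5ccccc5)c3O2)cc1 | intermediate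
18 | 2-(benzyloxy)-1-{3,4-bis(benzyloxy)-5-[(2S,4R)-7,8-bis(benzyloxy)-2-(4-benzyloxyphenyl)-3,4-dihydro-2H-chromen-4-yl]-2-fluorophenyl}ethan-1-one | C(c5ccccc5)Oc1ccc([C@@H]2C[C@@H](c3cc(C(=O)COCc5ccccc5)c(F)c(OCc5ccccc5)c3OCc5ccccc5)c3ccc(OCc5ccccc5)c(OCc5ccccc5)c3O2)cc1 | intermediate
19 | 4-(benzyloxy)benzaldehyde | O=Cc1ccc(OCc2ccccc2)cc1 | starting material
20 | (3R)-2-(benzyloxy)-3-[4-(benzyloxy)phenyl]-1-{3,4-bis(benzyloxy)-5-[(2S,4R)-7,8-bis(benzyloxy)-2-(4-benzyloxyphenyl)-3,4-dihydro-2H-chromen-4-yl]-2-fluorophenyl}-3-hydroxypropan-1-one, both C2 epimers, present as the ammonium alkoxide (not isolated) | C(c5ccccc5)Oc1ccc([C@@H]2C[C@@H](c3cc(C(=O)C(OCc5ccccc5)[C@H](O)c4ccc(OCc5ccccc5)cc4)c(F)c(OCc5ccccc5)c3OCc5ccccc5)c3ccc(OCc5ccccc5)c(OCc5ccccc5)c3O2)cc1 | intermediate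
21 | (2R,3R)-3,7,8-tris(benzyloxy)-2-[4-(benzyloxy)phenyl]-6-[(2S,4R)-7,8-bis(benzyloxy)-2-(4-benzyloxyphenyl)-3,4-dihydro-2H-chromen-4-yl]-2,3-dihydro-4H-chromen-4-one (2,3-trans) | C(c5ccccc5)Oc1ccc([C@@H]2C[C@@H](c3cc4c(c(OCc5ccccc5)c3OCc5ccccc5)O[C@H](c3ccc(OCc5ccccc5)cc3)[C@@H](OCc5ccccc5)C4=O)c3ccc(OCc5ccccc5)c(OCc5ccccc5)c3O2)cc1 | intermediate
22 | (2R,3S)-3,7,8-tris(benzyloxy)-2-[4-(benzyloxy)phenyl]-6-[(2S,4R)-7,8-bis(benzyloxy)-2-(4-benzyloxyphenyl)-3,4-dihydro-2H-chromen-4-yl]-2,3-dihydro-4H-chromen-4-one (2,3-cis; not isolated) | C(c5ccccc5)Oc1ccc([C@@H]2C[C@@H](c3cc4c(c(OCc5ccccc5)c3OCc5ccccc5)O[C@H](c3ccc(OCc5ccccc5)cc3)[C@H](OCc5ccccc5)C4=O)c3ccc(OCc5ccccc5)c(OCc5ccccc5)c3O2)cc1 | intermediate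
23 | (2R,3R,4R)-3,7,8-tris(benzyloxy)-2-[4-(benzyloxy)phenyl]-6-[(2S,4R)-7,8-bis(benzyloxy)-2-(4-benzyloxyphenyl)-3,4-dihydro-2H-chromen-4-yl]-3,4-dihydro-2H-chromen-4-ol (2,3-cis-3,4-cis) | C(c5ccccc5)Oc1ccc([C@@H]2C[C@@H](c3cc4c(c(OCc5ccccc5)c3OCc5ccccc5)O[C@H](c3ccc(OCc5ccccc5)cc3)[C@H](OCc5ccccc5)[C@@H]4O)c3ccc(OCc5ccccc5)c(OCc5ccccc5)c3O2)cc1 | intermediate
24 | (2R,3R,4R)-6-[(2S,4S)-7,8-dihydroxy-2-(4-hydroxyphenyl)-3,4-dihydro-2H-chromen-4-yl]-2-(4-hydroxyphenyl)-3,4-dihydro-2H-chromene-3,4,7,8-tetrol (CNP0209379.1) | Oc1ccc([C@@H]2C[C@@H](c3cc4c(c(O)c3O)O[C@H](c3ccc(O)cc3)[C@H](O)[C@@H]4O)c3ccc(O)c(O)c3O2)cc1 | target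

**Step count and risks**

Total steps: 13. Longest linear sequence: 10 steps (steps 1, 2, 3, 4, 8, 9, 10, 11, 12, 13).

Steps most likely to fail:

1. Step 11 (Proposed new method). The chiral cation may discriminate poorly between the equilibrating aldolates in the ring closure, giving low selectivity at lower C2. Dehydration of the aldolate to the α-benzyloxychalcone, or attack of hydroxide at C8a, may also divert material. The fallback uses classical flavonoid chemistry; it sets out from 18 and returns at 21.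
   - The fluorine of 18 is displaced by hydroxide (KOH, DMSO/H2O, 60 °C) to give 2-(benzyloxy)-1-{3,4-bis(benzyloxy)-5-[(2S,4R)-7,8-bis(benzyloxy)-2-(4-benzyloxyphenyl)-3,4-dihydro-2H-chromen-4-yl]-2-hydroxyphenyl}ethan-1-one F1.
   - Claisen–Schmidt condensation of F1 with 19 (KOH, EtOH, rt) should give the 2'-hydroxy-α-benzyloxychalcone F2.
   - Oxa-Michael ring closure (NaOAc, EtOH, reflux) should give the 2,3-trans 3-benzyloxyflavanones as a mixture of 21 and its lower-unit diastereomer, the (2S,3S)-ketone F3.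
   - The mixture enters step 12, where the (S,S) catalyst is expected to reduce only the (2R) series at a useful rate (kinetic resolution of flavanones by transfer hydrogenation is known). F3 remains as ketone and is separated, so at most half of the material is used.

2. Step 12. C3 epimerisation may be slow relative to direct reduction of the trans ketone, leading to the 3,4-trans alcohol. Prolonged exposure to base may erode C2 by ring opening, and any (2S) material from step 11 would remain as unreacted ketone. The fallback sets out from 21 and returns at 23.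
   - Deprotonation with LiN(SiMe3)2 (THF, −78 °C) gives the lithium enolate F4, in which A(1,2) strain with the 3-benzyloxy group places the 2-aryl group pseudo-axial.
   - Kinetic protonation with 2,6-di-tert-butyl-4-methylphenol at −78 °C should occur anti to that aryl group and give the cis-ketone 22, which is isolated cold.
   - Reduction under Luche conditions (NaBH4, CeCl3·7H2O, MeOH/THF, −78 °C) delivers hydride axially and anti to the axial 3-benzyloxy group, which should give 23.

3. Step 8. The flavan-4-yl cation may be captured by the benzyloxy-activated ring A of a second flavan molecule (oligomers) or lose a proton to the flav-3-ene faster than it is taken by the halogen-deactivated phenol. The 2,4-trans preference may also be modest. The fallback sets out from 7 and returns at 14.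
   - Alcohol 7 is converted with SOCl2 (CH2Cl2, −20 °C) into the 4-chloroflavan F5, used crude.
   - Phenol 12 is turned into its bromomagnesium phenolate (EtMgBr, toluene/CH2Cl2) and alkylated with F5. Coordination of the leaving chloride to magnesium delivers the benzylic carbon to the ortho position of the phenolate under non-acidic conditions, where the ether-protected rings of the flavan cannot compete.
   - Attack anti to the 2-aryl group is again expected, giving 14.

**Further compounds**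

F1 | step 11 | 2-(benzyloxy)-1-{3,4-bis(benzyloxy)-5-[(2S,4R)-7,8-bis(benzyloxy)-2-(4-benzyloxyphenyl)-3,4-dihydro-2H-chromen-4-yl]-2-hydroxyphenyl}ethan-1-one | C(c5ccccc5)Oc1ccc([C@@H]2C[C@@H](c3cc(C(=O)COCc5ccccc5)c(O)c(OCc5ccccc5)c3OCc5ccccc5)c3ccc(OCc5ccccc5)c(OCc5ccccc5)c3O2)cc1
F2 | step 11 | (2Z)-2-(benzyloxy)-3-[4-(benzyloxy)phenyl]-1-{3,4-bis(benzyloxy)-5-[(2S,4R)-7,8-bis(benzyloxy)-2-(4-benzyloxyphenyl)-3,4-dihydro-2H-chromen-4-yl]-2-hydroxyphenyl}prop-2-en-1-one | C(c5ccccc5)Oc1ccc([C@@H]2C[C@@H](c3cc(C(=O)/C(OCc5ccccc5)=C/c4ccc(OCc5ccccc5)cc4)c(O)c(OCc5ccccc5)c3OCc5ccccc5)c3ccc(OCc5ccccc5)c(OCc5ccccc5)c3O2)cc1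
F3 | step 11 | (2S,3S)-3,7,8-tris(benzyloxy)-2-[4-(benzyloxy)phenyl]-6-[(2S,4R)-7,8-bis(benzyloxy)-2-(4-benzyloxyphenyl)-3,4-dihydro-2H-chromen-4-yl]-2,3-dihydro-4H-chromen-4-one | C(c5ccccc5)Oc1ccc([C@@H]2C[C@@H](c3cc4c(c(OCc5ccccc5)c3OCc5ccccc5)O[C@@H](c3ccc(OCc5ccccc5)cc3)[C@H](OCc5ccccc5)C4=O)c3ccc(OCc5ccccc5)c(OCc5ccccc5)c3O2)cc1
F4 | step 12 | lithium (2R)-3,7,8-tris(benzyloxy)-2-[4-(benzyloxy)phenyl]-6-[(2S,4R)-7,8-bis(benzyloxy)-2-(4-benzyloxyphenyl)-3,4-dihydro-2H-chromen-4-yl]-2H-chromen-4-olate | C(c5ccccc5)Oc1ccc([C@@H]2C[C@@H](c3cc4c(c(OCc5ccccc5)c3OCc5ccccc5)O[C@H](c3ccc(OCc5ccccc5)cc3)C(OCc5ccccc5)=C4O[Li])c3ccc(OCc5ccccc5)c(OCc5ccccc5)c3O2)cc1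
F5 | step 8 | (2S)-7,8-bis(benzyloxy)-2-[4-(benzyloxy)phenyl]-4-chloro-3,4-dihydro-2H-chromene, both C4 epimers | C(c5ccccc5)Oc1ccc([C@@H]2CC(Cl)c3ccc(OCc5ccccc5)c(OCc5ccccc5)c3O2)cc1
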